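## Retrosynthetic overview

1. Structural feature: the triad C7 (benzylic CH2)–C8 (methine)–C9 (methyl), and its twin C7′–C8′–C9′, is a trans-2-arylcyclopropane ring C7–C8–C9 whose benzylic C7–C9 bond has been reduced. The C8–C8′ bond therefore joins two three-membered rings in a C2-symmetric bicyclopropyl that already holds (8R,8′R).
2. The arenes differ by one O-methyl only (C5–OH against C5′–OMe). Both come from one 4-benzyloxy-3,5-dimethoxyphenylzinc reagent, and one of the four homotopic OMe groups is removed last.
3. Disconnections, backwards: O–CH3 (oxidative demethylation); C7–C9 and C7′–C9′ re-closed (retro-hydrogenolysis); C7–aryl and C7′–aryl (decarboxylative arylation of the bicyclopropyl diacid); C7–C9, C8–C9, C7′–C9′ and C8′–C9′ (double directed Simmons–Smith on the E,E-dienediol from muconic acid).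
4. Ring order: the benzene rings are bought. Cyclopropane C7–C8–C9 and then C7′–C8′–C9′ are closed in one flask, carried through four steps, and both opened in one hydrogenolysis.

Key step: step 3

Assumption: the facial sense of the dioxaborolane is taken from E-3-substituted allylic alcohols, where the (4R,5R) reagent gives an (S)-configured carbinol-bearing ring carbon. The bicyclopropyl needed here is (R) at C7/C7′, so the (4S,5S) reagent is used.

Remark: the diaryl bicyclopropyls are drawn trans,trans. A cis ring arising in the radical coupling would converge, because C7/C7′ end as CH2.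

## Route

Step 1
Reactants: 1 trans,trans-muconic acid
Product: 2 dimethyl (2E,4E)-hexa-2,4-dienedioate
Conditions: MeOH, cat. H2SO4, reflux
Reagents that add atoms: methanol, CO
Why: Fischer esterification in excess methanol draws the sparingly soluble diacid into solution as the diester, and the all-trans diene, being the thermodynamic isomer, should keep its E,E geometry; no stereocentre is formed.

Step 2
Reactants: 2 dimethyl (2E,4E)-hexa-2,4-dienedioate
Product: 3 (2E,4E)-hexa-2,4-diene-1,6-diol
Conditions: DIBAL-H (4.5 equiv), CH2Cl2, −78 → 0 °C; aq Rochelle salt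
Reagents that add atoms: none
Why: DIBAL-H reduction of α,β-unsaturated esters is a 1,2-selective hydride reduction to allylic alcohols, so both E alkenes should pass through unchanged.

Step 3
Reactants: 3 (2E,4E)-hexa-2,4-diene-1,6-diol; 4 diiodomethane
Product: 6 [(1S,1′S,2R,2′R)-1,1′-bi(cyclopropane)-2,2′-diyl]dimethanol, via vinylcyclopropane diol 5 (not isolated)
Conditions: Et2Zn (5 equiv), CH2I2 (10 equiv), DME (5 equiv), CH2Cl2, −15 °C; then (4S,5S)-2-butyl-N,N,N′,N′-tetramethyl-1,3,2-dioxaborolane-4,5-dicarboxamide (2.4 equiv) and 3, −10 °C → rt; aq NH4Cl, then aq KOH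
Reagents that add atoms: diiodomethane 4, ICI (the two CH2 groups C9 and C9′)
Why: Each hydroxyl of 3 becomes an iodomethylzinc alkoxide that binds the Lewis-acidic boron of the dioxaborolane, and an amide carbonyl of the same ligand chelates the zinc carbenoid, so CH2 is passed to the adjacent alkene from inside a rigid chiral complex. The closest known reaction is the dioxaborolane-mediated enantioselective Simmons–Smith cyclopropanation of E-allylic alcohols, which has also been run in both directions on conjugated dienediols. Ring C7–C8–C9 and then ring C7′–C8′–C9′ are each closed by a concerted intermolecular [2+1] methylene transfer through a butterfly transition state, in which the two bonds to C9 (or C9′) form together. The absolute configuration of C7, C8, C7′ and C8′ is fixed by the (4S,5S) ligand, which selects the same alkene face at both ends, and the trans relation within each ring follows from stereospecific syn addition to the E alkenes. The step needs facial selectivity twice and full conversion of 5; the substrate secures this with one allylic OH per alkene at homotopic termini, so both events are directed and obey the reagent in the same sense. A single facial error gives the meso trans,trans diastereomer, which can be removed by chromatography or crystallisation, and this should raise the enantiopurity of 6.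

Step 4
Reactants: 6 [(1S,1′S,2R,2′R)-1,1′-bi(cyclopropane)-2,2′-diyl]dimethanol
Product: 8 (1S,1′S,2R,2′R)-1,1′-bi(cyclopropane)-2,2′-dicarboxylic acid, via bicyclopropyl dialdehyde 7 (not isolated)
Conditions: TEMPO (20 mol %), PhI(OAc)2 (4.6 equiv), MeCN–H2O 1:1, rt
Reagents that add atoms: water, O
Why: The TEMPO/PhI(OAc)2 oxoammonium oxidation in aqueous acetonitrile takes each primary alcohol through the aldehyde hydrate to the acid under near-neutral conditions that leave cyclopropanes closed, and only the immaterial C7/C7′ centres are enolisable, whereas C8/C8′ are not.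

Step 5
Reactants: 8 (1S,1′S,2R,2′R)-1,1′-bi(cyclopropane)-2,2′-dicarboxylic acid
Product: 9 bis(1,3-dioxoisoindolin-2-yl) (1S,1′S,2R,2′R)-1,1′-bi(cyclopropane)-2,2′-dicarboxylate
Conditions: N-hydroxyphthalimide (2.2 equiv), DIC (2.3 equiv), DMAP (10 mol %), CH2Cl2, rt
Reagents that add atoms: N-hydroxyphthalimide, ON1C(=O)c2ccccc2C1=O
Why: Carbodiimide (Steglich-type) esterification converts both acids into redox-active esters under mild conditions, with no change at any stereocentre.

Step 6
Reactants: 10 4-bromo-2,6-dimethoxyphenol
Product: 11 2-(benzyloxy)-5-bromo-1,3-dimethoxybenzene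
Conditions: BnBr, K2CO3, DMF, 50 °C
Reagents that add atoms: benzyl bromide, BrCc1ccccc1
Why: Williamson ether synthesis masks the acidic phenol, which would quench the organometallics of step 7, as a benzyl ether that is removed without an extra operation in step 8.

Step 7
Reactants: 9 bis(1,3-dioxoisoindolin-2-yl) (1S,1′S,2R,2′R)-1,1′-bi(cyclopropane)-2,2′-dicarboxylate; 11 2-(benzyloxy)-5-bromo-1,3-dimethoxybenzene
Product: 14 (1S,1′S,2R,2′R)-2,2′-bis[4-(benzyloxy)-3,5-dimethoxyphenyl]-1,1′-bi(cyclopropane), via aryllithium 12 (not isolated), via arylzinc chloride 13 (not isolated)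
Conditions: 11 (6 equiv), n-BuLi, THF, −78 °C; ZnCl2 (THF), −78 °C → rt; then 9, NiCl2·glyme (40 mol %), 4,4′-di-tert-butyl-2,2′-bipyridine (80 mol %), THF–DMF, rt
Reagents that add atoms: n-butyllithium, [Li]CCCC (Li, only in 12); zinc chloride, Cl[Zn]Cl (Zn and Cl, only in 13); nothing from a reagent stays in 14
Why: Bromine–lithium exchange and transmetalation give the arylzinc, and the nickel-catalysed decarboxylative Negishi-type arylation of redox-active esters, known for cyclopropyl esters, swaps each carboxyl for aryl through a C7 cyclopropyl σ-radical that neither opens nor involves C8; capture anti to the C8 substituent should favour the trans rings, and the C7 configuration is erased in step 8 in any case.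

Step 8
Reactants: 14 (1S,1′S,2R,2′R)-2,2′-bis[4-(benzyloxy)-3,5-dimethoxyphenyl]-1,1′-bi(cyclopropane)
Product: 16 4,4′-[(2R,3R)-2,3-dimethylbutane-1,4-diyl]bis(2,6-dimethoxyphenol), via debenzylated bicyclopropyl bisphenol 15 (not isolated)
Conditions: H2 (5 bar), 10% Pd/C, EtOH–AcOH 10:1, 50 °C
Reagents that add atoms: none
Why: Heterogeneous catalytic hydrogenolysis should first cleave the two benzyl ethers and then the strained benzylic C–C bond of each arylcyclopropane, where the C7–C9 edge is both benzylic and the least hindered toward the palladium surface, so C9 becomes the methyl and C7 the benzylic CH2 while every bond at C8/C8′ other than the one to the ring methylene stays intact and (8R,8′R) is inherited from step 3.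

Step 9
Reactants: 16 4,4′-[(2R,3R)-2,3-dimethylbutane-1,4-diyl]bis(2,6-dimethoxyphenol)
Product: 18 sauriol B, via ortho-quinone 17 (not isolated)
Conditions: IBX (0.7 equiv), THF, 0 °C → rt, dark; then aq Na2S2O4, rt; unreacted 16 recovered and resubmitted
Reagents that add atoms: 2-iodoxybenzoic acid (IBX), O=C1OI(=O)(O)c2ccccc12 (one O)
Why: In the IBX-mediated oxidative demethylation of 2-methoxyphenols the phenol binds iodine(V), oxygen is delivered to the methoxy-bearing ortho carbon and methanol is expelled to give the o-quinone, which dithionite reduces to the catechol; the four OMe groups of C2-symmetric 16 are homotopic, so any single event leads to 18, a deficit of oxidant limits reaction at the second ring, and no stereocentre is touched.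

## Compound list

1 | trans,trans-muconic acid | OC(=O)/C=C/C=C/C(=O)O | starting material
2 | dimethyl (2E,4E)-hexa-2,4-dienedioate | COC(=O)/C=C/C=C/C(=O)OC | intermediate
3 | (2E,4E)-hexa-2,4-diene-1,6-diol | OC/C=C/C=C/CO | intermediate
4 | diiodomethane | ICI | starting material
5 | (E)-3-[(1S,2R)-2-(hydroxymethyl)cyclopropyl]prop-2-en-1-ol | OC[C@@H]1C[C@H]1/C=C/CO | intermediate (not isolated)
6 | [(1S,1′S,2R,2′R)-1,1′-bi(cyclopropane)-2,2′-diyl]dimethanol | OC[C@@H]1C[C@H]1[C@@H]1C[C@H]1CO | intermediate
7 | (1S,1′S,2R,2′R)-1,1′-bi(cyclopropane)-2,2′-dicarbaldehyde | O=C[C@@H]1C[C@H]1[C@@H]1C[C@H]1C=O | intermediate (not isolated)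
8 | (1S,1′S,2R,2′R)-1,1′-bi(cyclopropane)-2,2′-dicarboxylic acid | OC(=O)[C@@H]1C[C@H]1[C@@H]1C[C@H]1C(=O)O | intermediate
9 | bis(1,3-dioxoisoindolin-2-yl) (1S,1′S,2R,2′R)-1,1′-bi(cyclopropane)-2,2′-dicarboxylate | O=C(ON1C(=O)c2ccccc2C1=O)[C@@H]1C[C@H]1[C@@H]1C[C@H]1C(=O)ON1C(=O)c2ccccc2C1=O | intermediate
10 | 4-bromo-2,6-dimethoxyphenol | COc1cc(Br)cc(OC)c1O | starting material
11 | 2-(benzyloxy)-5-bromo-1,3-dimethoxybenzene | COc1cc(Br)cc(OC)c1OCc1ccccc1 | intermediate
12 | [4-(benzyloxy)-3,5-dimethoxyphenyl]lithium | [Li]c1cc(OC)c(OCc2ccccc2)c(OC)c1 | intermediate (not isolated)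
13 | [4-(benzyloxy)-3,5-dimethoxyphenyl]zinc chloride | Cl[Zn]c1cc(OC)c(OCc2ccccc2)c(OC)c1 | intermediate (not isolated)
14 | (1S,1′S,2R,2′R)-2,2′-bis[4-(benzyloxy)-3,5-dimethoxyphenyl]-1,1′-bi(cyclopropane) | COc1cc(cc(OC)c1OCc1ccccc1)[C@@H]1C[C@H]1[C@@H]1C[C@H]1c1cc(OC)c(OCc2ccccc2)c(OC)c1 | intermediate
15 | 4,4′-[(1S,1′S,2R,2′R)-1,1′-bi(cyclopropane)-2,2′-diyl]bis(2,6-dimethoxyphenol) | COc1cc(cc(OC)c1O)[C@@H]1C[C@H]1[C@@H]1C[C@H]1c1cc(OC)c(O)c(OC)c1 | intermediate (not isolated)
16 | 4,4′-[(2R,3R)-2,3-dimethylbutane-1,4-diyl]bis(2,6-dimethoxyphenol) | COc1cc(C[C@@H](C)[C@H](C)Cc2cc(OC)c(O)c(OC)c2)cc(OC)c1O | intermediate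
17 | 5-[(2R,3R)-4-(4-hydroxy-3,5-dimethoxyphenyl)-2,3-dimethylbutyl]-3-methoxycyclohexa-3,5-diene-1,2-dione | COC1=CC(C[C@@H](C)[C@H](C)Cc2cc(OC)c(O)c(OC)c2)=CC(=O)C1=O | intermediate (not isolated)
18 | sauriol B, 5-[(2R,3R)-4-(4-hydroxy-3,5-dimethoxyphenyl)-2,3-dimethylbutyl]-3-methoxybenzene-1,2-diol | COc1cc(C[C@@H](C)[C@H](C)Cc2cc(OC)c(O)c(OC)c2)cc(O)c1O | target

## Step count and risks

Total step count: 9. Longest linear sequence: 8 (steps 1–5 and 7–9, from trans,trans-muconic acid); step 6 is a one-step side branch.

**Step 8.**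
- What may go wrong:
  - The more substituted benzylic bond C7–C8 may be cleaved instead, which straightens the chain.
  - The reaction may stall after one ring has opened.
  - C8 may epimerise through reversible β-hydride elimination and re-addition on palladium.
- Fallback: polar instead of surface-mediated opening, from 14 back to 16.
  - Solvomercuration of the arylcyclopropanes with Hg(OAc)2 in MeOH places the electrophile on the least substituted ring carbon C9 and methanol on the benzylic C7. This should give the bis(acetoxymercurio) bis(benzylic methyl ether) F1.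
  - Alkaline NaBH4 demercuration turns each CH2Hg into the C9 methyl and also reverses any aryl mercuration. This gives the 7,7′-dimethoxy dibenzyl ether F2.
  - H2 over Pd(OH)2/C in EtOH–AcOH then removes the benzylic OMe and the benzyl groups to reach 16.
  - C8/C8′ are not involved at any stage.

**Step 9.**
- What may go wrong:
  - The second ring may be oxidised, so that product is lost to a statistical distribution.
  - The o-quinone may dimerise or add phenol before it is reduced.
  - Oxidation may be diverted to a p-quinone methide at C7.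
- Fallback: the O-methyl difference is built into the aryl partners and the two couplings are run one after the other, from 9 (with 10 and 13) back to 18.
  - Compound 10 is mono-demethylated with BBr3 (1 equiv). The boron held at the free OH should cleave one neighbouring OMe and end as a cyclic catechol borate. This gives 5-bromo-3-methoxybenzene-1,2-diol F3.
  - BnBr/K2CO3 gives 1,2-bis(benzyloxy)-5-bromo-3-methoxybenzene F4.
  - n-BuLi gives the aryllithium F5, and ZnCl2 gives the arylzinc chloride F6.
  - Bis-ester 9 is treated with a deficit of 13 under the nickel conditions of step 7. This gives the monoaryl mono(redox-active ester) F7, which differs strongly in polarity from 9 and 14 and should be easy to separate.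
  - A second coupling with F6 gives the unsymmetrical diaryl bicyclopropyl F8.
  - The hydrogenolysis of step 8 converts F8 directly into 18. The core is C2-symmetric, so it does not matter which end receives which aryl group.

**Step 7.**
- What may go wrong:
  - The cyclopropyl radical may be reduced by hydrogen abstraction before nickel captures it.
  - The arylzinc may attack the activated ester as an acyl acceptor.
  - The arylzinc may homocouple. With two couplings per molecule, all of these losses count twice.
- Fallback: reversed polarity, from 9 back to 14.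
  - Copper-catalysed decarboxylative borylation (B2pin2, Cu(acac)2, LiOH·H2O, MgCl2, dioxane–DMF) gives the trans,trans bis(pinacolboronate) F9.
  - A double Suzuki–Miyaura coupling with aryl bromide 11 (Pd(OAc)2, RuPhos, K3PO4, toluene–H2O, 100 °C) proceeds with retention at the cyclopropyl carbon and gives 14.

## Further compounds

F1 | step 8 | dibenzyl ether of the 7,7′-dimethoxy-9,9′-bis(acetoxymercurio) lignan, C8/C8′ arranged as in 16, C7/C7′ not defined | COc1cc(cc(OC)c1OCc1ccccc1)C(OC)[C@@H](C[Hg]OC(C)=O)[C@H](C[Hg]OC(C)=O)C(OC)c1cc(OC)c(OCc2ccccc2)c(OC)c1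
F2 | step 8 | 7,7′-dimethoxy derivative of the dibenzyl ether of 16, C8/C8′ arranged as in 16, C7/C7′ not defined | COc1cc(cc(OC)c1OCc1ccccc1)C(OC)[C@@H](C)[C@H](C)C(OC)c1cc(OC)c(OCc2ccccc2)c(OC)c1
F3 | step 9 | 5-bromo-3-methoxybenzene-1,2-diol | COc1cc(Br)cc(O)c1O
F4 | step 9 | 1,2-bis(benzyloxy)-5-bromo-3-methoxybenzene | COc1cc(Br)cc(OCc2ccccc2)c1OCc1ccccc1
F5 | step 9 | [3,4-bis(benzyloxy)-5-methoxyphenyl]lithium | [Li]c1cc(OC)c(OCc2ccccc2)c(OCc2ccccc2)c1
F6 | step 9 | [3,4-bis(benzyloxy)-5-methoxyphenyl]zinc chloride | Cl[Zn]c1cc(OC)c(OCc2ccccc2)c(OCc2ccccc2)c1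
F7 | step 9 | 1,3-dioxoisoindolin-2-yl (1S,1′S,2R,2′R)-2′-[4-(benzyloxy)-3,5-dimethoxyphenyl]-1,1′-bi(cyclopropane)-2-carboxylate | COc1cc(cc(OC)c1OCc1ccccc1)[C@@H]1C[C@H]1[C@@H]1C[C@H]1C(=O)ON1C(=O)c2ccccc2C1=O
F8 | step 9 | (1S,1′S,2R,2′R)-2-[4-(benzyloxy)-3,5-dimethoxyphenyl]-2′-[3,4-bis(benzyloxy)-5-methoxyphenyl]-1,1′-bi(cyclopropane) | COc1cc(cc(OC)c1OCc1ccccc1)[C@@H]1C[C@H]1[C@@H]1C[C@H]1c1cc(OC)c(OCc2ccccc2)c(OCc2ccccc2)c1
F9 | step 7 | trans,trans-2,2′-bis(4,4,5,5-tetramethyl-1,3,2-dioxaborolan-2-yl)-1,1′-bi(cyclopropane), rings arranged as in 8 | CC1(C)OB(OC1(C)C)[C@@H]1C[C@H]1[C@@H]1C[C@H]1B1OC(C)(C)C(C)(C)O1
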